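**Plan**

- Retrosynthesis: with the two silyl ethers removed last, ring A is cut at C4a–C5, C5–C6, C7–C8 and C8–C8a, giving a (2S)-6-(diazoacetyl)-2-aryl-2,3-dihydro-4H-pyran-4-one and (triisopropylsilyloxy)acetylene. Ring C is then cut at C2–C3 and O1–C8a (aryl aldehyde plus a 1,3-bis(silyloxy)diene), and finally the aryl–geranyl bond.
- Enabling feature: ring A is a resorcinol fused on the C4a=C8a enol-ether bond of ring C, with the free 5-OH next to C4a, the 7-oxygen meta to it and hydrogens at C6 and C8. This is the pattern left by a ketene carbonyl (C5), a terminal ynol ether (C6, C7) and a diazo carbon (C8).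
- Forward order: ring B is bought as the bromosalicylaldehyde and the geranyl chain is joined by Stille coupling. Ring C arises by an asymmetric formal hetero-Diels–Alder reaction, the C6 ester is turned into the diazo ketone, ring A is closed by the photo-Wolff benzannulation, and buffered fluoride frees the phenols.
- Stereochemistry: C2, the only stereocentre, is set as S in the hetero-Diels–Alder step by the (S)-BINOL titanium catalyst (Si-face attack). It is a doubly donor-activated benzylic ether β to the C4 carbonyl, so strong acid and strong base are avoided afterwards. The E-olefin is taken from geranyl bromide.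

Key step: step 9

Remarks: geranyl stands for (2E)-3,7-dimethylocta-2,6-dien-1-yl; ring atoms are given in flavanone numbering (C4a and C8a are C5 and C6 of the pyranone). Assumption: the facial sense of the (S)-BINOL titanium catalyst is taken to be that established for benzaldehyde (Si face); if the adduct proved to be 2R, (R)-BINOL would be used.

**Step 1**
Reactants: 1 5-bromo-2-hydroxy-4-methoxybenzaldehyde
Product: 2 5-bromo-4-methoxy-2-(triisopropylsilyloxy)benzaldehyde
Conditions: iPr3SiCl, imidazole, DMF, 23 °C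
Reagents that add atoms: triisopropylsilyl chloride, CC(C)[Si](Cl)(C(C)C)C(C)C
Why: Imidazole-mediated O-silylation of the phenol (silyl ether formation) masks the only acidic hydrogen with a bulky group that should survive the coupling, the Lewis-acid step and the ketene chemistry and still leave with buffered fluoride at the end.

**Step 2**
Reactants: 3 geranyl bromide
Product: 4 tributyl(geranyl)stannane
Conditions: Bu3SnH, LiN(iPr)2, THF, 0 °C; then 3, −78 °C
Reagents that add atoms: tributyltin hydride (used as Bu3SnLi), CCCC[SnH](CCCC)CCCC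
Why: SN2 displacement of the primary allylic bromide by the stannyl anion at low temperature should give the allylic stannane with the trisubstituted E-olefin intact.

**Step 3**
Reactants: 2 5-bromo-4-methoxy-2-(triisopropylsilyloxy)benzaldehyde; 4 tributyl(geranyl)stannane
Product: 5 5-geranyl-4-methoxy-2-(triisopropylsilyloxy)benzaldehyde
Conditions: Pd(PPh3)4 (5 mol %), DMF, 90 °C
Reagents that add atoms: none
Why: Migita–Kosugi–Stille coupling under neutral, fluoride-free conditions should join the aryl carbon to the primary allyl terminus with the E-olefin retained, while the aldehyde and the aryl silyl ether are left alone.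

**Step 4**
Reactants: 6 methyl 2,4-dioxopentanoate
Product: 7 methyl (2Z)-2,4-bis(trimethylsilyloxy)penta-2,4-dienoate
Conditions: Me3SiOTf (2.2 equiv), Et3N, Et2O, 0 °C
Reagents that add atoms: trimethylsilyl trifluoromethanesulfonate, C[Si](C)(C)OS(=O)(=O)C(F)(F)F
Why: Soft enolisation and double O-silylation of the enolised 1,3-dicarbonyl unit (silyl enol ether formation) should give the 1,3-dioxygenated diene whose terminal CH2 is the nucleophilic site; the geometry of its trisubstituted olefin is of no consequence because that carbon becomes sp2 C6 of the pyranone.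

**Step 5**
Reactants: 5 5-geranyl-4-methoxy-2-(triisopropylsilyloxy)benzaldehyde; 7 methyl (2Z)-2,4-bis(trimethylsilyloxy)penta-2,4-dienoate
Product: 9 methyl (2S)-2-[5-geranyl-4-methoxy-2-(triisopropylsilyloxy)phenyl]-4-oxo-3,4-dihydro-2H-pyran-6-carboxylate, via aldol adduct 8 (not isolated)
Conditions: Ti(OiPr)4 (10 mol %), (S)-BINOL (20 mol %), 4 Å molecular sieves, Et2O, −20 to 0 °C; then CF3CO2H (cat.), CH2Cl2, 0 °C
Reagents that add atoms: none
Why: Formal hetero-Diels–Alder reaction in which the titanium BINOLate activates the aldehyde for Mukaiyama aldol addition of the diene terminus (C2–C3), adduct 8 then closes the O1–C6 bond of the pyranone and loses its silyl groups under a trace of acid, and the (S)-BINOL ligand is expected to expose the Si face of the aldehyde so that C2 is set as S under catalyst control.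

**Step 6**
Reactants: 9 methyl (2S)-2-[5-geranyl-4-methoxy-2-(triisopropylsilyloxy)phenyl]-4-oxo-3,4-dihydro-2H-pyran-6-carboxylate
Product: 10 (2S)-2-[5-geranyl-4-methoxy-2-(triisopropylsilyloxy)phenyl]-4-oxo-3,4-dihydro-2H-pyran-6-carboxylic acid
Conditions: Me3SnOH (3 equiv), ClCH2CH2Cl, 70 °C; cold 0.1 M aq. HCl work-up
Reagents that add atoms: trimethyltin hydroxide, C[Sn](C)(C)O
Why: Ester hydrolysis with Me3SnOH, a mild hydroxide donor that works near neutrality, should cleave the activated methyl ester without the C3 enolisation that would open the ring by β-elimination of O1 and erase C2.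

**Step 7**
Reactants: 10 (2S)-2-[5-geranyl-4-methoxy-2-(triisopropylsilyloxy)phenyl]-4-oxo-3,4-dihydro-2H-pyran-6-carboxylic acid
Product: 12 (2S)-6-(diazoacetyl)-2-[5-geranyl-4-methoxy-2-(triisopropylsilyloxy)phenyl]-2,3-dihydro-4H-pyran-4-one, via acid chloride 11 (not isolated)
Conditions: 1-chloro-N,N,2-trimethylprop-1-en-1-amine, CH2Cl2, 0 °C; then CH2N2 (1.5 equiv), Et3N (1.1 equiv), Et2O, −20 to 0 °C
Reagents that add atoms: diazomethane, C=[N+]=[N-]
Why: Acylation of diazomethane by the acid chloride (first stage of the Arndt–Eistert sequence), the chloride being made under neutral conditions with the α-chloroenamine, should outrun dipolar cycloaddition to the donor-substituted C5=C6 bond when diazomethane is kept near one equivalent and Et3N takes up the HCl.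

**Step 8**
Reactants: 13 acetylene
Product: 16 (triisopropylsilyloxy)acetylene, via lithium acetylide 14 (not isolated), via lithium ethynolate 15 (not isolated)
Conditions: n-BuLi, THF, −78 °C; t-BuOOLi (from t-BuOOH and LiN(SiMe3)2), −78 to −20 °C; iPr3SiOTf, −78 to 0 °C
Reagents that add atoms: tert-butyl hydroperoxide (as its lithium salt), CC(C)(C)OO; triisopropylsilyl trifluoromethanesulfonate, CC(C)[Si](OS(=O)(=O)C(F)(F)F)(C(C)C)C(C)C
Why: The lithium acetylide is oxidised at carbon by the electrophilic oxygen of lithium tert-butyl peroxide to the lithium ynolate, and the hard, bulky silyl triflate should silylate this ambident anion at oxygen (ynolate O-silylation) to give the distillable silyl ynol ether.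

**Step 9**
Reactants: 12 (2S)-6-(diazoacetyl)-2-[5-geranyl-4-methoxy-2-(triisopropylsilyloxy)phenyl]-2,3-dihydro-4H-pyran-4-one; 16 (triisopropylsilyloxy)acetylene
Product: 21 (2S)-2-[5-geranyl-4-methoxy-2-(triisopropylsilyloxy)phenyl]-5-hydroxy-7-(triisopropylsilyloxy)-2,3-dihydro-4H-chromen-4-one, via vinylketene 17 (not isolated), via cyclobutenone 18 (not isolated), via dienylketene 19 (not isolated), via cyclohexadienone 20 (not isolated)
Conditions: 16 (1.5 equiv), hν (300 nm, Pyrex), ClCH2CH2Cl, 23 °C; then 80 °C in the dark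
Reagents that add atoms: none
Why: Light expels N2 from 12 and the pyranonyl group shifts to the carbene carbon (Wolff rearrangement, making C8–C8a) to give vinylketene 17, whose central ketene carbon is attacked by the unsubstituted, nucleophilic carbon of ynol ether 16 in a regioselective [2+2] cycloaddition (C5–C6 and C7–C8) that gives the 3-silyloxy-4-vinylcyclobutenone 18. 4π electrocyclic opening of 18 gives dienylketene 19, and ring A closes by thermal disrotatory 6π electrocyclisation of this ketene onto C4a (C4a–C5), after which keto tautomer 20 enolises to the phenol. The closest known reaction type is the Danheiser benzannulation in its α-diazo ketone variant with siloxyalkynes, here run on a vinylketene whose alkene is the enol-ether bond of a dihydropyranone. No stereocentre is created, the sp3 carbons of 18 and 20 being transient, and C2 is a spectator that the neutral medium should leave untouched. The step needs regioselectivity in the [2+2] event, which the polarisation of the partners secures (the ketene carbonyl carbon is the only strong electrophile and the CH terminus of 16 the only nucleophilic carbon), so that the former ketene oxygen becomes the 5-hydroxyl and the silyloxy carbon becomes C7. Hydrogen bonding of the new 5-OH to the C4 carbonyl should keep the product phenol from capturing further ketene.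

**Step 10**
Reactants: 21 (2S)-2-[5-geranyl-4-methoxy-2-(triisopropylsilyloxy)phenyl]-5-hydroxy-7-(triisopropylsilyloxy)-2,3-dihydro-4H-chromen-4-one
Product: 22 kuwanon U
Conditions: Bu4NF, AcOH (1:1), THF, 0 to 23 °C
Reagents that add atoms: none
Why: Fluoride-induced desilylation of the two aryl silyl ethers, buffered with acetic acid so that no phenoxide or C3 enolate can open ring C to the chalcone, should free the 7- and 2'-hydroxyls and leave C2 and the geranyl chain unchanged.

**Compound list**

1 | 5-bromo-2-hydroxy-4-methoxybenzaldehyde | COc1cc(O)c(C=O)cc1Br | starting material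
2 | 5-bromo-4-methoxy-2-(triisopropylsilyloxy)benzaldehyde | COc1cc(O[Si](C(C)C)(C(C)C)C(C)C)c(C=O)cc1Br | intermediate
3 | geranyl bromide, (2E)-1-bromo-3,7-dimethylocta-2,6-diene | BrC/C=C(\C)CCC=C(C)C | starting material
4 | tributyl(geranyl)stannane | CCCC[Sn](CCCC)(CCCC)C/C=C(\C)CCC=C(C)C | intermediate
5 | 5-geranyl-4-methoxy-2-(triisopropylsilyloxy)benzaldehyde | COc1cc(O[Si](C(C)C)(C(C)C)C(C)C)c(C=O)cc1C/C=C(\C)CCC=C(C)C | intermediate
6 | methyl 2,4-dioxopentanoate | COC(=O)C(=O)CC(C)=O | starting material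
7 | methyl (2Z)-2,4-bis(trimethylsilyloxy)penta-2,4-dienoate | COC(=O)/C(O[Si](C)(C)C)=C/C(=C)O[Si](C)(C)C | intermediate
8 | methyl (2Z,6S)-6-[5-geranyl-4-methoxy-2-(triisopropylsilyloxy)phenyl]-4-oxo-2,6-bis(trimethylsilyloxy)hex-2-enoate | COc1cc(O[Si](C(C)C)(C(C)C)C(C)C)c([C@@H](O[Si](C)(C)C)CC(=O)/C=C(\O[Si](C)(C)C)C(=O)OC)cc1C/C=C(\C)CCC=C(C)C | intermediate (not isolated)
9 | methyl (2S)-2-[5-geranyl-4-methoxy-2-(triisopropylsilyloxy)phenyl]-4-oxo-3,4-dihydro-2H-pyran-6-carboxylate | COc1cc(O[Si](C(C)C)(C(C)C)C(C)C)c([C@@H]2CC(=O)C=C(C(=O)OC)O2)cc1C/C=C(\C)CCC=C(C)C | intermediate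
10 | (2S)-2-[5-geranyl-4-methoxy-2-(triisopropylsilyloxy)phenyl]-4-oxo-3,4-dihydro-2H-pyran-6-carboxylic acid | COc1cc(O[Si](C(C)C)(C(C)C)C(C)C)c([C@@H]2CC(=O)C=C(C(=O)O)O2)cc1C/C=C(\C)CCC=C(C)C | intermediate
11 | (2S)-2-[5-geranyl-4-methoxy-2-(triisopropylsilyloxy)phenyl]-4-oxo-3,4-dihydro-2H-pyran-6-carbonyl chloride | COc1cc(O[Si](C(C)C)(C(C)C)C(C)C)c([C@@H]2CC(=O)C=C(C(=O)Cl)O2)cc1C/C=C(\C)CCC=C(C)C | intermediate (not isolated)
12 | (2S)-6-(diazoacetyl)-2-[5-geranyl-4-methoxy-2-(triisopropylsilyloxy)phenyl]-2,3-dihydro-4H-pyran-4-one | COc1cc(O[Si](C(C)C)(C(C)C)C(C)C)c([C@@H]2CC(=O)C=C(C(=O)C=[N+]=[N-])O2)cc1C/C=C(\C)CCC=C(C)C | intermediate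
13 | acetylene | C#C | starting material
14 | lithium acetylide | [Li]C#C | intermediate (not isolated)
15 | lithium ethynolate | [Li]OC#C | intermediate (not isolated)
16 | (triisopropylsilyloxy)acetylene | C#CO[Si](C(C)C)(C(C)C)C(C)C | intermediate
17 | (2S)-2-[5-geranyl-4-methoxy-2-(triisopropylsilyloxy)phenyl]-6-(2-oxoethenyl)-2,3-dihydro-4H-pyran-4-one (vinylketene) | COc1cc(O[Si](C(C)C)(C(C)C)C(C)C)c([C@@H]2CC(=O)C=C(C=C=O)O2)cc1C/C=C(\C)CCC=C(C)C | intermediate (not isolated)
18 | (2S)-2-[5-geranyl-4-methoxy-2-(triisopropylsilyloxy)phenyl]-6-[4-oxo-2-(triisopropylsilyloxy)cyclobut-2-en-1-yl]-2,3-dihydro-4H-pyran-4-one (both epimers at the cyclobutene carbon) | COc1cc(O[Si](C(C)C)(C(C)C)C(C)C)c([C@@H]2CC(=O)C=C(C3C(=O)C=C3O[Si](C(C)C)(C(C)C)C(C)C)O2)cc1C/C=C(\C)CCC=C(C)C | intermediate (not isolated)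
19 | (2S)-2-[5-geranyl-4-methoxy-2-(triisopropylsilyloxy)phenyl]-6-[4-oxo-2-(triisopropylsilyloxy)buta-1,3-dien-1-yl]-2,3-dihydro-4H-pyran-4-one (ketene and pyranone carbons cis on the central C=C) | COc1cc(O[Si](C(C)C)(C(C)C)C(C)C)c([C@@H]2CC(=O)C=C(/C=C(\C=C=O)O[Si](C(C)C)(C(C)C)C(C)C)O2)cc1C/C=C(\C)CCC=C(C)C | intermediate (not isolated)
20 | (2S)-2-[5-geranyl-4-methoxy-2-(triisopropylsilyloxy)phenyl]-7-(triisopropylsilyloxy)-2,3-dihydro-4H-chromene-4,5(4aH)-dione (either configuration at C4a) | COc1cc(O[Si](C(C)C)(C(C)C)C(C)C)c([C@@H]2CC(=O)C3C(=O)C=C(O[Si](C(C)C)(C(C)C)C(C)C)C=C3O2)cc1C/C=C(\C)CCC=C(C)C | intermediate (not isolated)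
21 | (2S)-2-[5-geranyl-4-methoxy-2-(triisopropylsilyloxy)phenyl]-5-hydroxy-7-(triisopropylsilyloxy)-2,3-dihydro-4H-chromen-4-one | COc1cc(O[Si](C(C)C)(C(C)C)C(C)C)c([C@@H]2CC(=O)c3c(O)cc(O[Si](C(C)C)(C(C)C)C(C)C)cc3O2)cc1C/C=C(\C)CCC=C(C)C | intermediate
22 | kuwanon U, (2S)-2-(5-geranyl-2-hydroxy-4-methoxyphenyl)-5,7-dihydroxy-2,3-dihydro-4H-chromen-4-one | COc1cc(O)c([C@@H]2CC(=O)c3c(O)cc(O)cc3O2)cc1C/C=C(\C)CCC=C(C)C | target

**Count**

Total: 10 steps. Longest linear sequence: 7 steps (steps 1, 3, 5, 6, 7, 9, 10) from compound 1.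

**Steps most likely to fail, with fallbacks**

1. Step 9. The irradiation may excite the enone or aryl chromophores as well as the diazo ketone, so that enone photocycloaddition or sensitised E/Z isomerisation of the side chain competes, and the vinylketene may dimerise before the ynol ether captures it. The fallback generates the same ketene in the dark. Compound 12 is rearranged with PhCO2Ag (cat.) and Et3N in THF–H2O at 23 °C (Arndt–Eistert homologation) to [(2S)-2-[5-geranyl-4-methoxy-2-(triisopropylsilyloxy)phenyl]-4-oxo-3,4-dihydro-2H-pyran-6-yl]acetic acid F1. This is converted with 1-chloro-N,N,2-trimethylprop-1-en-1-amine in CH2Cl2 at 0 °C into the corresponding acetyl chloride F2. Slow addition of F2 to Et3N and 16 in toluene at 23 °C should give vinylketene 17 by dehydrochlorination and cyclobutenone 18 by [2+2] cycloaddition; warming to 80 °C then carries 18 through 19 and 20 to compound 21, where the route is rejoined.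

2. Step 5. The ester-bearing diene may add too slowly to the hindered, electron-rich aldehyde, or facial control may be incomplete. The fallback builds ring C stepwise from aldehyde 5. Brown allylboration with (−)-B-allyldiisopinocampheylborane (Et2O, −78 °C, ethanolamine work-up) should give (1S)-1-[5-geranyl-4-methoxy-2-(triisopropylsilyloxy)phenyl]but-3-en-1-ol F3 by Si-face addition. Wacker oxidation of the terminal olefin (PdCl2 cat., CuCl, O2, DMF–H2O) gives (4S)-4-[5-geranyl-4-methoxy-2-(triisopropylsilyloxy)phenyl]-4-hydroxybutan-2-one F4. Claisen condensation of its dianion (LiN(SiMe3)2, 2.2 equiv, THF, −78 °C) with dimethyl oxalate gives methyl (6S)-6-[5-geranyl-4-methoxy-2-(triisopropylsilyloxy)phenyl]-6-hydroxy-2,4-dioxohexanoate F5, and catalytic CF3CO2H in CH2Cl2 at 0 °C cyclodehydrates F5 to compound 9.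

3. Step 7. Dipolar cycloaddition of diazomethane to the acceptor-substituted C5=C6 bond may compete with acylation and consume the material as a pyrazoline. The fallback avoids diazomethane. Acid chloride 11, made from 10 as before, is coupled with MeZnCl and Pd(PPh3)4 (cat.) in THF at 0 °C (Negishi acylation) to give (2S)-6-acetyl-2-[5-geranyl-4-methoxy-2-(triisopropylsilyloxy)phenyl]-2,3-dihydro-4H-pyran-4-one F6. Kinetic enolisation of the more acidic acetyl group (LiN(SiMe3)2, THF, −78 °C) and trapping with CF3CO2CH2CF3 gives (2S)-2-[5-geranyl-4-methoxy-2-(triisopropylsilyloxy)phenyl]-6-(4,4,4-trifluoro-3-oxobutanoyl)-2,3-dihydro-4H-pyran-4-one F7. Detrifluoroacetylative diazo transfer (MeSO2N3, Et3N, H2O, MeCN, 23 °C) then returns compound 12.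

**Further compounds**

F1 | step 9 | [(2S)-2-[5-geranyl-4-methoxy-2-(triisopropylsilyloxy)phenyl]-4-oxo-3,4-dihydro-2H-pyran-6-yl]acetic acid | COc1cc(O[Si](C(C)C)(C(C)C)C(C)C)c([C@@H]2CC(=O)C=C(CC(=O)O)O2)cc1C/C=C(\C)CCC=C(C)C
F2 | step 9 | [(2S)-2-[5-geranyl-4-methoxy-2-(triisopropylsilyloxy)phenyl]-4-oxo-3,4-dihydro-2H-pyran-6-yl]acetyl chloride | COc1cc(O[Si](C(C)C)(C(C)C)C(C)C)c([C@@H]2CC(=O)C=C(CC(=O)Cl)O2)cc1C/C=C(\C)CCC=C(C)C
F3 | step 5 | (1S)-1-[5-geranyl-4-methoxy-2-(triisopropylsilyloxy)phenyl]but-3-en-1-ol | COc1cc(O[Si](C(C)C)(C(C)C)C(C)C)c([C@@H](O)CC=C)cc1C/C=C(\C)CCC=C(C)C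
F4 | step 5 | (4S)-4-[5-geranyl-4-methoxy-2-(triisopropylsilyloxy)phenyl]-4-hydroxybutan-2-one | COc1cc(O[Si](C(C)C)(C(C)C)C(C)C)c([C@@H](O)CC(C)=O)cc1C/C=C(\C)CCC=C(C)C
F5 | step 5 | methyl (6S)-6-[5-geranyl-4-methoxy-2-(triisopropylsilyloxy)phenyl]-6-hydroxy-2,4-dioxohexanoate | COc1cc(O[Si](C(C)C)(C(C)C)C(C)C)c([C@@H](O)CC(=O)CC(=O)C(=O)OC)cc1C/C=C(\C)CCC=C(C)C
F6 | step 7 | (2S)-6-acetyl-2-[5-geranyl-4-methoxy-2-(triisopropylsilyloxy)phenyl]-2,3-dihydro-4H-pyran-4-one | COc1cc(O[Si](C(C)C)(C(C)C)C(C)C)c([C@@H]2CC(=O)C=C(C(C)=O)O2)cc1C/C=C(\C)CCC=C(C)C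
F7 | step 7 | (2S)-2-[5-geranyl-4-methoxy-2-(triisopropylsilyloxy)phenyl]-6-(4,4,4-trifluoro-3-oxobutanoyl)-2,3-dihydro-4H-pyran-4-one | COc1cc(O[Si](C(C)C)(C(C)C)C(C)C)c([C@@H]2CC(=O)C=C(C(=O)CC(=O)C(F)(F)F)O2)cc1C/C=C(\C)CCC=C(C)C
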